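## Numbering used throughout

1 divanillin · 2 bis(MOM) dialdehyde · 3 methyltriphenylphosphonium bromide · 4 methylenetriphenylphosphorane (not isolated) · 5 bis(MOM) divinyl biaryl · 6 carbon dioxide · 7 magnesium dicarboxylate (not isolated) · 8 bis(MOM) diacid · 9 target

## Analysis of the target

The target 9 is a C2-symmetric 2,2'-biphenol, the 5,5'-linked dehydrodimer of dihydroferulic acid. It consists of two identical guaiacyl rings joined through the carbons ortho to their phenolic hydroxyls. Each ring is numbered C1 (side chain), C3 (OMe), C4 (OH) and C5 (aryl–aryl bond), and the chain is numbered C7 (benzylic CH2), C8 (CH2) and C9 (CO2H); only C2 and C6 carry hydrogen. There is no stereocentre. The C5–C5' axis has only two ortho substituents (the C4 and C4' oxygens), so its rotamers interconvert freely and the route has no stereochemical task. The sensitive groups are the two electron-rich phenols, which are acidic and easily oxidised, and the two carboxylic acids, which make the late intermediates polar. The difficulty is economy, not complexity: a tetra-oxygenated biaryl with a fixed substitution pattern must be reached, and every operation must succeed twice on one molecule without the rings being oxidised or alkylated. The plan rests on the position of C9, one bond beyond a C7–C8 unit on C1: an aryl–CH2–CH2–CO2H chain results when hydrogen is added to C7 and carbon dioxide to C8 of an aryl–CH=CH2 group. That alkene descends from a C7 aldehyde, and the dialdehyde that already holds the biaryl bond and the full oxygen pattern is divanillin 1.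

## Retrosynthetic reasoning

**9 to 8.** The last operation should only unmask the phenols. Free phenols cannot be carried further back: they would act as acids at a cathode, they make vinylarenes prone to polymerisation, and as phenoxides they deactivate a para aldehyde towards an ylide. The two aryl O–CH2 acetal bonds of the bis(methoxymethyl) ether 8 are therefore cut first. Methoxymethyl ethers have no acidic hydrogen, are inert to base, ylides and electrons, and are removed by dilute aqueous mineral acid, which leaves the propanoic acid chains and the aryl methyl ethers alone.

**8 to 5 and 6.** The C8–C9 and C8'–C9' bonds are cut. This is the only carbon–carbon disconnection of the chain that releases a one-carbon fragment already at the acid oxidation level, carbon dioxide 6, and it leaves the divinyl biaryl 5. Cutting C7–C8 or C1–C7 instead would call for benzylic or aryl halides and two-carbon or three-carbon ester partners, with hydrolysis or reduction afterwards. The forward reaction has to add hydrogen to C7 and 6 to C8 at both alkenes in one operation. It must avoid carboxylation at C7, uptake of a second molecule of 6, simple saturation of the alkene and chain growth between vinyl groups. The benzylic position directs the regiochemistry. The carboxylates first appear as the salt 7 and are protonated to 8 on work-up.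

**5 to 2 and 4.** Each C7=C8 double bond is cut to a C7 aldehyde and a one-carbon ylide. The ylide 4 is made in the flask from the phosphonium salt 3. This brings C8 in as a single carbon, needs no geometry control because the alkenes are terminal, and tolerates the acetals of dialdehyde 2.

**2 to 1.** The two O–CH2 acetal bonds are cut again, now on the aldehyde stage, which leads to divanillin 1. Compound 1 supplies all twelve ring carbons, the C5–C5' bond, the four ring oxygens and C7 at the aldehyde level, so no aryl–aryl bond has to be made and the symmetry of 9 is used from the first step.

## Alternatives that were turned down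

**Alternative 1:** Both benzene rings would be built from acyclic material.
- **Disconnection.** In each ring the C2–C3 and C5–C6 bonds are cut. C3–C4–C5 then comes from a ketone with its two alpha carbons, and C2–C1–C6 from a three-carbon dielectrophile that carries the chain. Because C5 and C5' are bonded, the two ketones are the two halves of the symmetric 1,4-diketone A2 (1,6-dimethoxyhexane-2,5-dione). The three-carbon partner is the 2-substituted vinamidinium salt A3, which bears the CH2CH2CO2Me group.
- **Forward key step.** A base-mediated double condensation of A2 with two equivalents of A3. Each ketone reacts through both alpha carbons, amine is lost, and each ring aromatises to a phenol, giving the dimethyl ester A1.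
- **For.** No protecting group and no redox adjustment are needed, the substitution pattern follows from connectivity alone, and A1 is one saponification from 9. On protecting-group economy and on the number of operations after the key step this plan is as strong as the chosen one or stronger.
- **Against.** Neither A2 nor A3 is a stock compound, and each needs its own synthesis, so the total count exceeds four steps. A2 is a 1,4-diketone with four enolisable positions, and under the base the annulation needs, intramolecular aldol condensation to a cyclopentenone is a direct competitor. After the first ring has formed, the phenoxide sits next to a CH2–C(=O) chain and can divert to a benzofuran by cyclodehydration. Four carbon–carbon bonds and two aromatisations would have to succeed in one flask.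
- **Comparison.** The chosen route buys the whole biaryl core in 1 and confines its risk to two identical bond formations on a side chain.

**Alternative 2:** Only ring A would be built, on a preformed ring B.
- **Disconnection.** C6–C1 and C4–C5 of ring A are cut. C5–C6 comes from the acetyl group of A5, a benzyl-protected dihydroferulic ester acylated at C5. C1–C4 comes from the ynone A6, which has the ester chain on the alkyne terminus and a benzyloxymethyl group on the ketone.
- **Forward key step.** The methyl-ketone enolate of A5 adds in conjugate fashion to the alkyne carbon of A6 that bears the chain. The CH2OBn carbon then condenses onto the aryl ketone, and dehydration and tautomerisation give the phenol A4.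
- **For.** The regiochemistry of ring A is unambiguous, and the approach would also serve biaryls with two different rings. On that flexibility it is stronger than the chosen route.
- **Against.** A4 has a free hydroxyl at C3 of ring A, where 9 has a methyl ether, and a benzyl ether at C4. O-methylation, double hydrogenolysis and double saponification must therefore follow. A5 and A6 both need several steps. A6 offers the base three acidic sites (the CH2 next to the ketone, the propargylic CH2 and the CH2 next to the ester), so isomerisation to an allenyl ketone and self-condensation compete. The enolate of A5 can also add to the carbonyl group instead of the alkyne, and only one alkene geometry of the adduct can close the ring.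
- **Comparison.** The plan discards the symmetry of 9 and roughly doubles the number of distinct operations. The chosen route treats both halves at once in four steps.

**Alternative 3:** The chain would be extended at C7 by a malonate.
- **Disconnection.** The C7–C8 bonds are cut, giving a benzylic electrophile at C7 and a malonate carbon as C8. The electrophile is masked as the bis-Mannich base A8, which would come from divanillin 1 by double reductive amination.
- **Forward key step.** Heating A8 with dimethyl malonate A9 and an alkoxide base expels the amine. The para-quinone methide A10 forms at one ring and then its counterpart at the other, and malonate adds to each exocyclic carbon to give the tetraester A7. Hydrolysis and double decarboxylation would finish the synthesis.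
- **For.** The chemistry is classical and needs no protecting group and no electrochemical cell, the starting material is the same, and the step count is about equal. On robustness of the individual reactions this alternative is as strong as the chosen route and arguably stronger.
- **Against.** The malonate C–H of A7 is still acidic, so it can add to a second molecule of A10. With two electrophilic sites per molecule this joins biaryls into oligomers unless A9 is used in large excess. The phenoxide oxygen is a further nucleophile for A10. Expulsion of a tertiary amine from a para-hydroxybenzyl position needs forcing temperatures or prior quaternisation. The end game is a thermal double decarboxylation on an oxidation-prone biphenol, and it discards one of every three carbons brought in by A9.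
- **Comparison.** The chosen strategy introduces exactly the missing carbon, alone and already at the acid oxidation level, from carbon dioxide 6. Nothing is discarded, no late heating is needed, and only a mild acetal hydrolysis follows the key step.

Key step: step 3

## Route

Remark on the chemistry: divanillin 1 is taken as a purchasable compound (it is traded as a flavouring substance). The biaryl axis is not configurationally stable, so no compound of the route needs a stereodescriptor. The counter-ion of A3 is assumed to be hexafluorophosphate.

Step 1
Reactants: 1 divanillin (6,6'-dihydroxy-5,5'-dimethoxybiphenyl-3,3'-dicarbaldehyde)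
Product: 2 5,5'-dimethoxy-6,6'-bis(methoxymethoxy)biphenyl-3,3'-dicarbaldehyde
Conditions: MOMCl, K2CO3, DMF, 0 °C to rt
Reagents that add atoms: chloromethyl methyl ether (MOMCl), COCCl
Why: O-alkylation of both phenoxides by the reactive alpha-chloro ether (Williamson-type ether synthesis); the para-formyl group makes each phenol acidic enough for K2CO3, and DMF should dissolve the sparingly soluble dialdehyde as its dianion. The aldehydes are not enolisable and do not react.

Step 2
Reactants: 2 5,5'-dimethoxy-6,6'-bis(methoxymethoxy)biphenyl-3,3'-dicarbaldehyde; 3 methyltriphenylphosphonium bromide
Product: 5 3,3'-dimethoxy-2,2'-bis(methoxymethoxy)-5,5'-divinylbiphenyl, via methylenetriphenylphosphorane 4 (not isolated)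
Conditions: Ph3PCH3Br, KOtBu, THF, 0 °C; then 2, 0 °C to rt; product kept cold with a trace of BHT
Reagents that add atoms: methyltriphenylphosphonium bromide (3), C[P+](c1ccccc1)(c1ccccc1)c1ccccc1.[Br-]
Why: Double Wittig methylenation; the unstabilised ylide 4 adds to both unhindered aryl aldehydes and the oxaphosphetanes collapse to terminal alkenes, which have no geometry to control. The MOM acetals are inert to the ylide and to tert-butoxide.

Step 3
Reactants: 5 3,3'-dimethoxy-2,2'-bis(methoxymethoxy)-5,5'-divinylbiphenyl; 6 carbon dioxide
Product: 8 3,3'-[5,5'-dimethoxy-6,6'-bis(methoxymethoxy)biphenyl-3,3'-diyl]dipropanoic acid, via magnesium dicarboxylate 7 (not isolated)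
Conditions: undivided cell, glassy-carbon cathode, Mg anode, CO2 (1 atm, continuous stream), H2O (a few equiv per alkene), n-Bu4NBF4, DMF, constant current, dilute in 5, 0 °C to rt; then cold dilute HCl to pH 3
Reagents that add atoms: carbon dioxide (6), O=C=O
Why: This is the electroreductive anti-Markovnikov (beta-selective) hydrocarboxylation of a vinylarene with CO2 and a proton donor, a reaction type established for styrenes and applied here to both vinyl groups of one molecule. Because a vinylarene carrying two oxygen donors is harder to reduce than CO2, the cathode most plausibly gives its first electron to CO2, and the CO2 radical anion adds to the terminal carbon C8; should the alkene be reduced first, its radical anion attacks CO2 through the same terminal carbon, so both paths lead to one intermediate. In either case the unpaired electron is left on the benzylic carbon C7, where the ring stabilises it, and this places the carboxyl group on C8 and not on C7. The benzylic radical is reduced at the working potential to the benzylic anion, which the added water protonates; the amount of water is chosen so that protonation outruns capture of a second CO2 (the route to the arylsuccinate) without turning the current over to hydrogen evolution. The dissolving Mg anode supplies magnesium ions instead of an oxidant, so nothing in the undivided cell can oxidise the electron-rich arenes, and the carboxylates accumulate as the salt 7. No ring is closed and no stereocentre is created. The MOM acetals have neither an acidic hydrogen nor a reducible group and should pass unchanged, and the two vinyl groups sit on different rings of a twisted biaryl and react independently, so one electrolysis forms both C8–C9 bonds. Acidification is done cold and only to pH 3 so that the aryl MOM ethers survive, and extraction into aqueous NaHCO3 followed by re-acidification should separate diacid 8 from neutral by-products.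

Step 4
Reactants: 8 3,3'-[5,5'-dimethoxy-6,6'-bis(methoxymethoxy)biphenyl-3,3'-diyl]dipropanoic acid
Product: 9 3,3'-(6,6'-dihydroxy-5,5'-dimethoxybiphenyl-3,3'-diyl)dipropanoic acid (the target)
Conditions: 2 M aq HCl, THF, 40 °C, under N2
Reagents that add atoms: none
Why: Acid-catalysed hydrolysis of the two aryl methoxymethyl acetals through the oxocarbenium ion releases both phenols. The carboxylic acids, the aryl methyl ethers and the biaryl bond are stable to dilute aqueous acid, and with no alcohol solvent present the acids cannot esterify.

## Compound list

1 | divanillin (6,6'-dihydroxy-5,5'-dimethoxybiphenyl-3,3'-dicarbaldehyde) | COc1cc(C=O)cc(-c2cc(C=O)cc(OC)c2O)c1O | starting material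
2 | 5,5'-dimethoxy-6,6'-bis(methoxymethoxy)biphenyl-3,3'-dicarbaldehyde | COCOc1c(OC)cc(C=O)cc1-c1cc(C=O)cc(OC)c1OCOC | intermediate
3 | methyltriphenylphosphonium bromide | C[P+](c1ccccc1)(c1ccccc1)c1ccccc1.[Br-] | starting material
4 | methylenetriphenylphosphorane | C=P(c1ccccc1)(c1ccccc1)c1ccccc1 | intermediate (not isolated)
5 | 3,3'-dimethoxy-2,2'-bis(methoxymethoxy)-5,5'-divinylbiphenyl | C=Cc1cc(OC)c(OCOC)c(-c2cc(C=C)cc(OC)c2OCOC)c1 | intermediate
6 | carbon dioxide | O=C=O | starting material
7 | magnesium 3,3'-[5,5'-dimethoxy-6,6'-bis(methoxymethoxy)biphenyl-3,3'-diyl]dipropanoate | COCOc1c(OC)cc(CCC(=O)[O-])cc1-c1cc(CCC(=O)[O-])cc(OC)c1OCOC.[Mg+2] | intermediate (not isolated)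
8 | 3,3'-[5,5'-dimethoxy-6,6'-bis(methoxymethoxy)biphenyl-3,3'-diyl]dipropanoic acid | COCOc1c(OC)cc(CCC(=O)O)cc1-c1cc(CCC(=O)O)cc(OC)c1OCOC | intermediate
9 | 3,3'-(6,6'-dihydroxy-5,5'-dimethoxybiphenyl-3,3'-diyl)dipropanoic acid | COc1cc(CCC(=O)O)cc(-c2cc(CCC(=O)O)cc(OC)c2O)c1O | target

## Step count and risk

Total step count: 4. Longest linear sequence: 4 steps (1 to 2 to 5 to 8 to 9).

**Step 3 (key step).**
- What may go wrong: the benzylic radical formed after the first carbon–carbon bond may add to a vinyl group of another molecule before it is reduced. With two vinyl groups per molecule this chain growth would give cross-linked oligomers.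
- A second difficulty is the electron-rich alkene, which is a slow acceptor for the nucleophilic CO2 radical anion. Current can then drain into formate, oxalate or hydrogen, and conversion may stall at the stage where only one chain is complete.
- Too little water would allow uptake of a second CO2 at C7. Too much would favour plain saturation of the alkene. Magnesium carbonate or hydroxide may also coat the anode in wet DMF.
- Partial loss of a MOM group in the acidic work-up would not matter, since step 4 removes both.
- Fallback: leave the electrochemical path at dialdehyde 2 and build the chain by carbonyl olefination. Horner–Wadsworth–Emmons reaction of 2 with triethyl phosphonoacetate (NaH, THF) should give diethyl (2E,2'E)-3,3'-[5,5'-dimethoxy-6,6'-bis(methoxymethoxy)biphenyl-3,3'-diyl]bis(prop-2-enoate) F1. Hydrogenation (H2, Pd/C, EtOAc) should give diethyl 3,3'-[5,5'-dimethoxy-6,6'-bis(methoxymethoxy)biphenyl-3,3'-diyl]dipropanoate F2. Saponification (NaOH, THF/H2O, then cold acidification to pH 3) rejoins the route at 8.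

**Step 2.**
- What may go wrong: the electron-rich divinyl biaryl may be lost through radical or acid-induced polymerisation while it is concentrated and chromatographed to remove the phosphine oxide. Incomplete olefination of the second aldehyde is a lesser concern.
- Fallback: from 2, a Peterson olefination. Addition of Me3SiCH2MgCl in THF should give 1,1'-[5,5'-dimethoxy-6,6'-bis(methoxymethoxy)biphenyl-3,3'-diyl]bis[2-(trimethylsilyl)ethan-1-ol] F3, a mixture of diastereomers of no consequence. KH in THF should then trigger syn-elimination of silanolate and rejoin the route at 5. The silicon by-product is removed by washing and evaporation, so 5 can go to the electrolysis without chromatography.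

**Step 4.**
- What may go wrong: the formaldehyde set free, or the methoxymethyl cation before it is hydrolysed, may attack the activated ring position C6 (para to the methoxy group) of a liberated biphenol and cause hydroxymethylation or methylene bridging. The free biphenol may also darken by air oxidation on warming.
- Fallback: from 8, treatment with anhydrous HCl in methanol at rt transfers the MOM groups to the solvent as dimethoxymethane and at the same time esterifies the acids (Fischer esterification). This should give dimethyl 3,3'-(6,6'-dihydroxy-5,5'-dimethoxybiphenyl-3,3'-diyl)dipropanoate F4, the same structure as A1. Saponification with NaOH in degassed THF/H2O and acidification then arrives at 9.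

## Further compounds

F1 | step 3 | diethyl (2E,2'E)-3,3'-[5,5'-dimethoxy-6,6'-bis(methoxymethoxy)biphenyl-3,3'-diyl]bis(prop-2-enoate) | CCOC(=O)/C=C/c1cc(OC)c(OCOC)c(-c2cc(/C=C/C(=O)OCC)cc(OC)c2OCOC)c1
F2 | step 3 | diethyl 3,3'-[5,5'-dimethoxy-6,6'-bis(methoxymethoxy)biphenyl-3,3'-diyl]dipropanoate | CCOC(=O)CCc1cc(OC)c(OCOC)c(-c2cc(CCC(=O)OCC)cc(OC)c2OCOC)c1
F3 | step 2 | 1,1'-[5,5'-dimethoxy-6,6'-bis(methoxymethoxy)biphenyl-3,3'-diyl]bis[2-(trimethylsilyl)ethan-1-ol] (mixture of diastereomers) | C[Si](C)(C)CC(O)c1cc(OC)c(OCOC)c(-c2cc(C(O)C[Si](C)(C)C)cc(OC)c2OCOC)c1
F4 | step 4 | dimethyl 3,3'-(6,6'-dihydroxy-5,5'-dimethoxybiphenyl-3,3'-diyl)dipropanoate | COC(=O)CCc1cc(OC)c(O)c(-c2cc(CCC(=O)OC)cc(OC)c2O)c1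
A1 | alternative 1 | dimethyl 3,3'-(6,6'-dihydroxy-5,5'-dimethoxybiphenyl-3,3'-diyl)dipropanoate | COC(=O)CCc1cc(OC)c(O)c(-c2cc(CCC(=O)OC)cc(OC)c2O)c1
A2 | alternative 1 | 1,6-dimethoxyhexane-2,5-dione | COCC(=O)CCC(=O)COC
A3 | alternative 1 | [3-(dimethylamino)-2-(3-methoxy-3-oxopropyl)prop-2-en-1-ylidene]dimethylammonium hexafluorophosphate | COC(=O)CCC(C=[N+](C)C)=CN(C)C.F[P-](F)(F)(F)(F)F
A4 | alternative 2 | dimethyl 3,3'-[6,6'-bis(benzyloxy)-5-hydroxy-5'-methoxybiphenyl-3,3'-diyl]dipropanoate | COC(=O)CCc1cc(O)c(OCc2ccccc2)c(-c2cc(CCC(=O)OC)cc(OC)c2OCc2ccccc2)c1
A5 | alternative 2 | methyl 3-[3-acetyl-4-(benzyloxy)-5-methoxyphenyl]propanoate | COC(=O)CCc1cc(OC)c(OCc2ccccc2)c(C(C)=O)c1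
A6 | alternative 2 | methyl 7-(benzyloxy)-6-oxohept-4-ynoate | COC(=O)CCC#CC(=O)COCc1ccccc1
A7 | alternative 3 | tetramethyl 2,2'-[(6,6'-dihydroxy-5,5'-dimethoxybiphenyl-3,3'-diyl)bis(methylene)]dimalonate | COC(=O)C(Cc1cc(OC)c(O)c(-c2cc(CC(C(=O)OC)C(=O)OC)cc(OC)c2O)c1)C(=O)OC
A8 | alternative 3 | 5,5'-bis[(dimethylamino)methyl]-3,3'-dimethoxybiphenyl-2,2'-diol | CN(C)Cc1cc(OC)c(O)c(-c2cc(CN(C)C)cc(OC)c2O)c1
A9 | alternative 3 | dimethyl malonate | COC(=O)CC(=O)OC
A10 | alternative 3 | 2-[5-(dimethylaminomethyl)-2-hydroxy-3-methoxyphenyl]-6-methoxy-4-methylidenecyclohexa-2,5-dien-1-one | C=C1C=C(OC)C(=O)C(=C1)c1cc(CN(C)C)cc(OC)c1O
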